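One millimole of solid substrate carried to triple product costs 3 millimoles of coupling partner, if each step takes one.

in all of them: solid substrate 45 mM
- Saturday's: coupling partner 30 mM; run made earlier
- Wednesday's: coupling partner 68 mM; run made earlier
- flask: coupling partner 45.0 mM; time 2.0 d

| run | time / h | solid substrate / % | first product / % |
|---|---|---|---|
| Saturday's | 6.00 | 74 | 5 |
| Saturday's | 15.0 | 45 | 6 |
| Saturday's | 20.0 | 33 | 4 |
| Saturday's | 30.0 | 19 | 9 |
| Saturday's | 40.0 | 17 | 5 |
| Saturday's | 50.0 | 8 | 9 |
| Wednesday's | 4.00 | 82 | 1 |
| Wednesday's | 6.00 | 73 | 4 |
| Wednesday's | 8.00 | 63 | 6 |
| Wednesday's | 15.0 | 36 | 10 |
| Wednesday's | 20.0 | 25 | 5 |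
| Wednesday's | 30.0 | 3 | 6 |
| Wednesday's | 50.0 | 1 | 4 |

(each reading ± 2 percentage points)

1. the solid substrate standing at 2.0 d, as a percentage of the solid substrate charged (only what is still solid)
2. the first product standing at 2.0 d, as a percentage of the solid substrate charged
3. the double product standing at 2.0 d, as a percentage of the solid substrate charged
4. the triple product standing at 2.0 d, as a percentage of the solid substrate charged

- at the start none of the solid substrate is in solution
- a reading or a percentage of double product counts all its forms, free or not

I first asked whether first product stands or moves on. On Wednesday's run the solid had fallen to 3% by 30.0 h, yet first product read 6%, so it had not piled up, and I took it to move on up the ladder. Next I asked how far the partner reaches, treating coupling partner as the limiting reagent. I reckoned the top share, the share of the solid substrate charged that the partner can carry to triple product, and the flask's charges give 33.3%. That is the crossing: once the partner was spent, I expected whatever still dissolved to stay uncoupled. I therefore took that share as the ceiling on triple product, and I expected triple product ahead of double product. The solid read 8% on Saturday's run and 1% on Wednesday's at 50.0 h, so I looked for a few percent in the flask.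

The forecast gave solid substrate 4%, first product 6%, double product 40% and triple product 5%, “Assuming the partner is nearly spent, with double product favoured”. My reckoning differed from it in putting triple product ahead.

The flask gave solid substrate 3.53%, first product 6.63%, double product 9.20% and triple product 17.7%.

    starting material + coupling partner → first product (k = 18.0 /M/h)
    coupling partner + first product → double product (k = 46.0 /M/h)
    coupling partner + double product → triple product (k = 19.0 /M/h)
    crystals ⇌ double product, rate k4*(cs4 - [double product]) while solid is left; crystals form when [double product] > cs4 (solubility = 16.0 mM, k = 5.80 /h)
    solid substrate ⇌ starting material, rate k5*(cs5 - [starting material]) while solid is left; crystals form when [starting material] > cs5 (solubility = 30.0 mM, k = 0.0730 /h)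
    coupling partner → decomposed reagent (k = 0.0380 /h)

Triple product in the flask stood at 17.7%, less than the top share of 33.3%, with coupling partner at 0% of its charge and decomposed reagent at 9.89 mM. The neighbouring flask, charged with 110 mM of coupling partner and read at the same time, has a top share of 81.5%. It held first product 6.60%, double product 9.31% and triple product 49.5%, the last less than its top share. Its coupling partner stood at 0%, its solid substrate at 0%, and its decomposed reagent at 31.9 mM.

The data come from a simulation with made-up constants; noise was put on by code.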